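The numbers in the tables stem from a simulated flask on assumed constants, and the scatter is random.

**Impossible row.** Target above 100 percent of the substrate charged is impossible, yet plain scaling of the earlier runs asks for it. Watch where that scaling breaks.

| flask | substrate | partner | initiator | remark | time |
|---|---|---|---|---|---|
| Friday's | 0.34 mM | 0.75 mM | 10 µM | run made earlier |  |
| Monday's | 0.25 mM | 0.75 mM | 10 µM | run made earlier |  |
| grey | 0.50 mM | 0.750 mM | 10 µM |  | 6.0 min |
| amber | 0.50 mM | 0.750 mM | 20 µM |  | 6.0 min |
| teal | 0.50 mM | 0.750 mM | 40 µM |  | 6.0 min |
| violet | 0.50 mM | 0.750 mM | 80 µM |  | 6.0 min |
| green | 0.50 mM | 0.750 mM | 150 µM |  | 6.0 min |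

| run | time / s | target / % |
|---|---|---|
| Friday's | 10.0 | 5.6 |
| Friday's | 12.0 | 8.4 |
| Friday's | 20.0 | 10.7 |
| Friday's | 30.0 | 17.1 |
| Friday's | 50.0 | 22.3 |
| Friday's | 80.0 | 23.4 |
| Monday's | 10.0 | 9.8 |
| Monday's | 12.0 | 12.0 |
| Monday's | 20.0 | 16.5 |
| Monday's | 30.0 | 20.3 |
| Monday's | 50.0 | 29.9 |
| Monday's | 80.0 | 36.1 |

(standard deviation of a reading: 1 percentage point)

1. amount of target at the end, in percent of the substrate charged for grey, amber, teal, violet, green, in this order
2. how that number moves from the first to the last of them (falls all the way / falls, then rises / rises all the way / hardly changes / rises, then falls)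

- percentages count the substrate that a species holds: one ended chains A counts as two
- by-product is meant together with its crystals
- solid, in amounts per volume of the solution: crystals
- the earlier runs were read with a standard deviation of 1 percentage point
- what may be going on: initiator -> 2 initiating radical; substrate + initiating radical -> capped initiator + first chain carrier; partner + first chain carrier -> target + second chain carrier; substrate + second chain carrier -> by-product + first chain carrier; first chain carrier -> ended carrier; 2 first chain carrier -> ended chains A; 2 second chain carrier -> ended chains B; crystals <-> by-product; partner -> decomposed reagent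
- "hardly changes" means that all values lie within two and a half points (for a concentration: within two and a half percent of the largest)
- no earlier run changes the charge of initiator; that part of a forecast is a guess

**Counting half-lives.** Both earlier runs pass half their last reading just after 20.0 s. I take that reading as the half-life of initiator. It is far shorter than the time allowed, and 18.0 half-lives fit in. So you are asking for an end value. But the last reading stands at 4.00 half-lives, so it needs a small correction upward.

**Chain yield.** Take c(target) at the end divided by c(initiator) charged, the target per initiator charged. Corrected and averaged over both runs, it reads 9.06. For grey that gives 18.1 %, for amber 36.2 % and for teal 72.5 %. For green it gives 272 %, an impossible figure.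

**The ceiling.** That scaling is the weak link, so I reforge it. Each initiator gives two radicals, so one radical's chain makes 4.53 target, the kinetic chain length. Such a chain spends one substrate per target and one more on the carrier that ends it. So at that chain length target comes to 81.9 % of the substrate spent. My row stops there at violet and green. No earlier run changes the initiator, so this part is a guess.

**The forecast.** It gives 19 %, 35 %, 58 %, 68 % and 62 %, so its shape is rises, then falls, where my row climbs and then stands flat. It says of its last step: “That decline at high charge is a guess, since no earlier run varied initiator.”

**The flask.** It gives 18.7 %, 30.4 %, 46.3 %, 66.1 % and 59.5 %, so the shape is rises, then falls, turning at 83 µM.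

    initiator → 2 initiating radical (k = 0.0300 s⁻¹)
    substrate + initiating radical → capped initiator + first chain carrier (k = 8.30 × 10⁶ M⁻¹ s⁻¹)
    partner + first chain carrier → target + second chain carrier (k = 2.70 × 10⁵ M⁻¹ s⁻¹)
    substrate + second chain carrier → by-product + first chain carrier (k = 1.40 × 10⁶ M⁻¹ s⁻¹)
    first chain carrier → ended carrier (k = 26.0 s⁻¹)
    2 first chain carrier → ended chains A (k = 7.00 × 10⁸ M⁻¹ s⁻¹)
    2 second chain carrier → ended chains B (k = 2.30 × 10⁶ M⁻¹ s⁻¹)
    crystals ⇌ by-product, rate k8*(cs8 - [by-product]) while solid is left; crystals form when [by-product] > cs8 (solubility = 0.150 mM, k = 2.50 s⁻¹)
    partner → decomposed reagent (k = 0.00320 s⁻¹)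

**Green's shortfall.** Target per initiator charged is 9.35 in grey, beside the 9.06 carried over. In green it is 1.98, and the substrate charged there allows 3.33. First chain carrier pairing into ended chains A is the main reason that green stops short of that figure, at 60 % of what is missing, so watch that step in green. With that step taken away, green rises from 59.5 % to 83.9 %, which is 2.80 target per initiator charged.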